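**Plan**
1. Enabling feature: each of the three C5 units is bound through its C1 to an arene carbon ortho to a phenol oxygen (C6 beside O5 and C8 beside O7 on ring A, C3' beside O4' on ring B). This is the footprint of a [3,3] shift from an O-CMe2-CH=CH2 or O-CMe2-C≡CH ether. C6 and C8 are the only C-H positions of ring A, and C3'/C5' of ring B are homotopic.
2. Cuts: first the pyran ring D (C3'-CH= and O4'-CMe2) together with C6-CH2 and C8-CH2, which leads back to an isomeric tris-ether of (2S)-naringenin. Then O1-C2 of ring C, the Cα=Cβ bond of the chalcone, and the three O-CMe2 ether bonds.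
3. Forward order: rings A and B are bought and one C5 chloride etherifies both. The ring A alkynes are semihydrogenated, an aldol condensation joins the halves, and ring C is closed. Ring D is closed last in a reagent-free isomerisation, in which the ring A ethers (until then the phenol protection) become the two prenyl groups.
4. Stereochemistry: the only stereocentre, C2 (S), comes from catalyst control in the thiourea-catalysed oxa-Michael closure of ring C and is carried unchanged through the last step.

Key step: step 6

Of the quinidine- and quinine-derived 9-epi-amino thioureas, the one that gives the 2S series in step 5 is identified by a test reaction.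

**Step 1**
Reactants: 1 2,4,6-trihydroxyacetophenone; 2 3-chloro-3-methylbut-1-yne
Product: 3 1-[2-hydroxy-4,6-bis(2-methylbut-3-yn-2-yloxy)phenyl]ethanone
Conditions: 2 (2.3 equiv), DBU (2.5 equiv), CuCl2·2H2O (1 mol %), MeCN, 0 °C
Reagents that add atoms: 3-chloro-3-methylbut-1-yne (compound 2), C#CC(C)(C)Cl
Why: Copper-catalysed O-propargylation of phenols by a tertiary propargylic chloride (through a copper allenylidene) should take two hydroxyls and leave free the third, which is locked in the hydrogen bond to the acetyl group, and the low temperature keeps the electron-rich ethers from rearranging.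

**Step 2**
Reactants: 3 1-[2-hydroxy-4,6-bis(2-methylbut-3-yn-2-yloxy)phenyl]ethanone
Product: 4 1-[2-hydroxy-4,6-bis(2-methylbut-3-en-2-yloxy)phenyl]ethanone
Conditions: H2 (1 atm, stopped after 2 equiv), 5% Pd on CaCO3 poisoned with Pb(OAc)2 (Lindlar catalyst), quinoline, EtOAc, rt
Reagents that add atoms: none
Why: Lindlar semihydrogenation stops terminal alkynes at the alkene and leaves the aryl ketone, the phenol and the allylic C-O bonds untouched, which is the standard passage from aryl 1,1-dimethylpropargyl to aryl 1,1-dimethylallyl ethers.

**Step 3**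
Reactants: 5 4-hydroxybenzaldehyde; 2 3-chloro-3-methylbut-1-yne
Product: 6 4-(2-methylbut-3-yn-2-yloxy)benzaldehyde
Conditions: 2 (1.3 equiv), DBU (1.4 equiv), CuCl2·2H2O (1 mol %), MeCN, 0 °C to rt
Reagents that add atoms: 3-chloro-3-methylbut-1-yne (compound 2), C#CC(C)(C)Cl
Why: This is the same copper-catalysed O-propargylation of a phenol, in which the aldehyde is inert and the electron-poor ether does not rearrange at these temperatures.

**Step 4**
Reactants: 4 1-[2-hydroxy-4,6-bis(2-methylbut-3-en-2-yloxy)phenyl]ethanone; 6 4-(2-methylbut-3-yn-2-yloxy)benzaldehyde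
Product: 7 (E)-2'-hydroxy-4',6'-bis(2-methylbut-3-en-2-yloxy)-4-(2-methylbut-3-yn-2-yloxy)chalcone
Conditions: KOH (aq., excess), EtOH, rt; then cold dilute AcOH to pH 6
Reagents that add atoms: none
Why: Claisen-Schmidt condensation of a methyl ketone with a non-enolisable aldehyde gives the (E)-enone under thermodynamic control, the 2'-phenoxide keeps the chalcone open in strong base, and the tertiary ethers and the alkyne (no propargylic hydrogen) are stable to hydroxide at room temperature.

**Step 5**
Reactants: 7 (E)-2'-hydroxy-4',6'-bis(2-methylbut-3-en-2-yloxy)-4-(2-methylbut-3-yn-2-yloxy)chalcone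
Product: 8 (2S)-5,7-bis(2-methylbut-3-en-2-yloxy)-2-[4-(2-methylbut-3-yn-2-yloxy)phenyl]-2,3-dihydro-4H-chromen-4-one
Conditions: N-[3,5-bis(trifluoromethyl)phenyl]thiourea of 9-amino-9-deoxy-epi-quinidine or 9-amino-9-deoxy-epi-quinine (10 mol %; whichever gives the 2S product), toluene, 0 °C to rt, stopped at full conversion
Reagents that add atoms: none
Why: In this asymmetric intramolecular oxa-Michael addition (biomimetic chalcone-flavanone isomerisation, 6-endo-trig) the thiourea binds the enone carbonyl, the quinuclidine deprotonates the 2'-hydroxyl and the chiral pocket exposes one face of Cβ, so C2 is set as S by catalyst control, and only one flavanone can form because only one hydroxyl is free.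

**Step 6**
Reactants: 8 (2S)-5,7-bis(2-methylbut-3-en-2-yloxy)-2-[4-(2-methylbut-3-yn-2-yloxy)phenyl]-2,3-dihydro-4H-chromen-4-one
Product: 12 (2S)-5,7-dihydroxy-2-(2,2-dimethyl-2H-chromen-6-yl)-6,8-bis(3-methylbut-2-en-1-yl)-2,3-dihydro-4H-chromen-4-one (target), via diprenyl propargyl ether 9 (not isolated), via allenylphenol 10 (not isolated), via vinyl quinone methide 11 (not isolated)
Conditions: degassed 1,2-dichlorobenzene (0.02 M), silanised glass, argon, 110 °C then 170 °C in one operation
Reagents that add atoms: none
Why: On warming, the two aryl 1,1-dimethylallyl ethers undergo aromatic Claisen rearrangement through chair transition states (O5 to C6, O7 to C8) and enolise to the 5,7-diol 9; at the higher temperature the ring B ether undergoes the propargyl Claisen rearrangement to C3', the allenyl dienone enolises to 10, a [1,5]-hydrogen shift from O4'-H to the central allene carbon gives the (Z)-vinyl o-quinone methide 11, and 11 closes to the chromene. The closest known reaction types are the thermal rearrangement of aryl 1,1-dimethylallyl ethers to o-prenylphenols and the thermal conversion of aryl 1,1-dimethylpropargyl ethers into 2,2-dimethyl-2H-chromenes, both standard on flavonoid and coumarin ethers and run here in one operation. Ring D closes by a thermal disrotatory oxa-6π electrocyclisation that joins O4' to the CMe2 carbon, after the [3,3] shift has made the C3'-CH bond. No stereocentre is created; C2 is a spectator, its racemisation would need prior enolisation of C4/C3 or a free 4'-phenoxide, and the neutral, aprotic, base-free medium and the alkylated O4' are chosen to suppress both. Regioselectivity on ring A is secured because C6 and C8 are the only migration termini that carry hydrogen: a shift onto C4a or onto an already prenylated carbon gives a dienone that cannot enolise and reverts, and the competing Cope exit would have to form a hindered C8-CMe2 bond. Ring B poses no regiochemical question, since C3' and C5' are homotopic in the para-substituted ring.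

**Compound list**
1 | 2,4,6-trihydroxyacetophenone | CC(=O)c1c(O)cc(O)cc1O | starting material
2 | 3-chloro-3-methylbut-1-yne | C#CC(C)(C)Cl | starting material
3 | 1-[2-hydroxy-4,6-bis(2-methylbut-3-yn-2-yloxy)phenyl]ethanone | CC(=O)c1c(O)cc(OC(C)(C)C#C)cc1OC(C)(C)C#C | intermediate
4 | 1-[2-hydroxy-4,6-bis(2-methylbut-3-en-2-yloxy)phenyl]ethanone | CC(=O)c1c(O)cc(OC(C)(C)C=C)cc1OC(C)(C)C=C | intermediate
5 | 4-hydroxybenzaldehyde | O=Cc1ccc(O)cc1 | starting material
6 | 4-(2-methylbut-3-yn-2-yloxy)benzaldehyde | O=Cc1ccc(OC(C)(C)C#C)cc1 | intermediate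
7 | (E)-2'-hydroxy-4',6'-bis(2-methylbut-3-en-2-yloxy)-4-(2-methylbut-3-yn-2-yloxy)chalcone | O=C(/C=C/c1ccc(OC(C)(C)C#C)cc1)c1c(O)cc(OC(C)(C)C=C)cc1OC(C)(C)C=C | intermediate
8 | (2S)-5,7-bis(2-methylbut-3-en-2-yloxy)-2-[4-(2-methylbut-3-yn-2-yloxy)phenyl]-2,3-dihydro-4H-chromen-4-one | O=C1C[C@@H](c2ccc(OC(C)(C)C#C)cc2)Oc2cc(OC(C)(C)C=C)cc(OC(C)(C)C=C)c21 | intermediate
9 | (2S)-5,7-dihydroxy-6,8-bis(3-methylbut-2-en-1-yl)-2-[4-(2-methylbut-3-yn-2-yloxy)phenyl]-2,3-dihydro-4H-chromen-4-one | CC(C)=CCc1c(O)c(CC=C(C)C)c2c(c1O)C(=O)C[C@@H](c1ccc(OC(C)(C)C#C)cc1)O2 | intermediate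
10 | (2S)-5,7-dihydroxy-2-[4-hydroxy-3-(3-methylbuta-1,2-dien-1-yl)phenyl]-6,8-bis(3-methylbut-2-en-1-yl)-2,3-dihydro-4H-chromen-4-one | CC(C)=CCc1c(O)c(CC=C(C)C)c2c(c1O)C(=O)C[C@@H](c1ccc(O)c(C=C=C(C)C)c1)O2 | intermediate
11 | (2S)-5,7-dihydroxy-6,8-bis(3-methylbut-2-en-1-yl)-2-[(3Z)-3-(3-methylbut-2-en-1-ylidene)-4-oxocyclohexa-1,5-dien-1-yl]-2,3-dihydro-4H-chromen-4-one | CC(C)=CCc1c(O)c(CC=C(C)C)c2c(c1O)C(=O)C[C@@H](C1=C/C(=C/C=C(C)C)C(=O)C=C1)O2 | intermediate
12 | (2S)-5,7-dihydroxy-2-(2,2-dimethyl-2H-chromen-6-yl)-6,8-bis(3-methylbut-2-en-1-yl)-2,3-dihydro-4H-chromen-4-one | CC(C)=CCc1c(O)c(CC=C(C)C)c2c(c1O)C(=O)C[C@@H](c1ccc3c(c1)C=CC(C)(C)O3)O2 | target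

Total step count: 6. Longest linear sequence: 5 (steps 1, 2, 4, 5, 6).

**Steps most likely to fail**

**Step 6.**
- Risk: configuration at C2 may erode slowly through reversible opening of ring C during the hot phase, and a ring A allyl group may leak through a Cope shift to the wrong terminus.
- Fallback: it sets out from 8 and comes back at 12, and it replaces the sigmatropic closure of ring D by π-acid catalysis.
- First stage: 8 is heated only to about 100-110 °C in toluene. This should suffice for the two allyl Claisen shifts, and the diprenyl propargyl ether 9 is isolated.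
- Second stage: 9 is cycloisomerised with Ph3PAuNTf2 (cat.) in CH2Cl2 at room temperature. This is a 6-endo-dig hydroarylation of the terminal alkyne, activated by cationic monovalent gold, by C3', followed by protodeauration. The unhindered alkyne should bind gold far better than the trisubstituted prenyl alkenes.
- No compound outside the list is made (F0).

**Step 5.**
- Risk: facial selectivity may be poor, the strongly chelated and hindered phenol may add sluggishly, and the enantiomeric purity may decay because the amine catalyst also promotes the reverse reaction.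
- Fallback: it sets out from 7 and comes back at 8.
- Cyclisation: 7 is cyclised without control (NaOAc, EtOH, 60 °C) to the racemic flavanone F1.
- Resolution: F1 is resolved kinetically by asymmetric transfer hydrogenation with RuCl(p-cymene)[(R,R)-TsDPEN] (cat.), HCO2H/Et3N, EtOAc, rt, run to about half conversion.
- Sense of the resolution: the catalyst imposes 4R and hydride arrives anti to the 2-aryl group, so the 2R enantiomer is the matched one. It is reduced to the cis-(2R,4R)-flavan-4-ol F2, and (2S)-8 is left behind and separated by chromatography.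

**Step 1.**
- Risk: C-alkylation of the phloroglucinol nucleus may compete, the third hydroxyl may be etherified, or the ethers may rearrange and cyclise prematurely.
- Fallback: it sets out from 1 and comes back at 4, bypassing 3 and the semihydrogenation.
- Reaction: decarboxylative O-allylation of Tsuji-Trost type with commercial tert-butyl 2-methylbut-3-en-2-yl carbonate, Pd(PPh3)4 (cat.), THF, 0 °C. This delivers the branched tertiary aryl ethers as the kinetic products.
- No compound outside the list is made (F0).

**Further compounds**
F0 | step 6 | none | none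
F1 | step 5 | racemic 5,7-bis(2-methylbut-3-en-2-yloxy)-2-[4-(2-methylbut-3-yn-2-yloxy)phenyl]-2,3-dihydro-4H-chromen-4-one | O=C1CC(c2ccc(OC(C)(C)C#C)cc2)Oc2cc(OC(C)(C)C=C)cc(OC(C)(C)C=C)c21
F2 | step 5 | (2R,4R)-5,7-bis(2-methylbut-3-en-2-yloxy)-2-[4-(2-methylbut-3-yn-2-yloxy)phenyl]-3,4-dihydro-2H-chromen-4-ol | O[C@@H]1C[C@H](c2ccc(OC(C)(C)C#C)cc2)Oc2cc(OC(C)(C)C=C)cc(OC(C)(C)C=C)c21
F0 | step 1 | none | none
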